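**Plan**
Numbering is that of the naphthoquinone: C1=O beside C2–OMe, ring fusion C4a/C8a, C6 benzyl, C7 methyl, C8 aryl.
1. Retrosynthesis: the benzyl ethers are removed, C4=O is taken back to C4–H of a 2-methoxy-1-naphthol, and the oxygenated ring is cut at C1–C2 and C4–C4a. This gives a tetrasubstituted N,N-diethylbenzamide (amide carbon = C1) and acrolein dimethyl acetal (C2–C4 with the OMe). The arene is cut at C6–CH2 and C8–aryl back to a resorcylate.
2. Enabling feature: C1 sits on C8a between the C8 aryl group and the only free ortho position, C4a–H. As a tertiary amide it steers metalation to C4a alone and then accepts the methoxy-bearing allyl terminus C2, which fixes OMe beside C1 and leaves C4 para to the C1 hydroxyl for oxidation.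
3. Forward: the benzenoid ring (C4a–C8a) is bought and dressed by two triflate cross-couplings (C6 benzyl, then C8 aryl). The second ring is closed in one flask, C4 is oxygenated, and the benzyl ethers are removed last.
4. Stereochemistry: none to set. The target has no stereocentre, and the C8–aryl axis (no ortho substituent on the guaiacyl ring) rotates freely.

Key step: step 7

Assumption: compounds 1, 3, 9 and 11 are taken as commercially available.

**Step 1**
Reactants: 1 methyl 2,4-dihydroxy-3-methylbenzoate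
Product: 2 methyl 2-hydroxy-3-methyl-4-(trifluoromethylsulfonyloxy)benzoate
Conditions: PhNTf2 (1.05 equiv), Et3N, CH2Cl2, 0 °C to rt
Reagents that add atoms: N-phenylbis(trifluoromethanesulfonimide), O=S(=O)(N(c1ccccc1)S(=O)(=O)C(F)(F)F)C(F)(F)F
Why: Selective phenol triflation should occur at the free, more acidic 4-OH, because the 2-OH is held in a hydrogen bond to the ester carbonyl.

**Step 2**
Reactants: 3 [4-(benzyloxy)-3-methoxyphenyl]methanol
Product: 4 1-(benzyloxy)-4-(chloromethyl)-2-methoxybenzene
Conditions: SOCl2, CH2Cl2, 0 °C to rt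
Reagents that add atoms: thionyl chloride, O=S(Cl)Cl
Why: Deoxychlorination of an electron-rich benzylic alcohol through its chlorosulfite should be fast and clean.

**Step 3**
Reactants: 2 methyl 2-hydroxy-3-methyl-4-(trifluoromethylsulfonyloxy)benzoate; 4 1-(benzyloxy)-4-(chloromethyl)-2-methoxybenzene
Product: 6 methyl 4-[4-(benzyloxy)-3-methoxybenzyl]-2-hydroxy-3-methylbenzoate, via benzylzinc chloride 5 (not isolated)
Conditions: 4, zinc dust, LiCl, THF, 25 °C; then 2, Pd(OAc)2 (2 mol %), SPhos (4 mol %), THF, 25 to 50 °C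
Reagents that add atoms: none
Why: LiCl-assisted zinc insertion into the benzylic chloride followed by Negishi coupling with the aryl triflate should form the C6–CH2 bond, since Pd(OAc)2/SPhos couplings of benzylic zinc chlorides tolerate a hydrogen-bonded phenol.

**Step 4**
Reactants: 6 methyl 4-[4-(benzyloxy)-3-methoxybenzyl]-2-hydroxy-3-methylbenzoate
Product: 7 4-[4-(benzyloxy)-3-methoxybenzyl]-N,N-diethyl-2-hydroxy-3-methylbenzamide
Conditions: AlMe3 (3 equiv), Et2NH (3 equiv), toluene, sealed tube, 0 to 100 °C; aqueous Rochelle salt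
Reagents that add atoms: diethylamine, CCNCC
Why: AlMe3-mediated ester aminolysis (Me2AlNEt2 formed in the flask, ester activated through the aluminium phenoxide chelate) should give the tertiary amide needed later as director and internal electrophile.

**Step 5**
Reactants: 7 4-[4-(benzyloxy)-3-methoxybenzyl]-N,N-diethyl-2-hydroxy-3-methylbenzamide
Product: 8 3-[4-(benzyloxy)-3-methoxybenzyl]-6-(diethylcarbamoyl)-2-methylphenyl trifluoromethanesulfonate
Conditions: Tf2O, pyridine, CH2Cl2, 0 °C to rt
Reagents that add atoms: trifluoromethanesulfonic anhydride, O=S(=O)(OS(=O)(=O)C(F)(F)F)C(F)(F)F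
Why: Triflation of the remaining, hindered phenol with the more reactive anhydride should proceed, as no other nucleophilic OH or NH is present.

**Step 6**
Reactants: 8 3-[4-(benzyloxy)-3-methoxybenzyl]-6-(diethylcarbamoyl)-2-methylphenyl trifluoromethanesulfonate; 9 [4-(benzyloxy)-3-methoxyphenyl]boronic acid
Product: 10 2-[4-(benzyloxy)-3-methoxyphenyl]-4-[4-(benzyloxy)-3-methoxybenzyl]-N,N-diethyl-3-methylbenzamide
Conditions: Pd(OAc)2 (5 mol %), SPhos (10 mol %), K3PO4, toluene/H2O, 100 °C
Reagents that add atoms: none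
Why: Suzuki–Miyaura coupling of the di-ortho-substituted aryl triflate with an unhindered boronic acid should form the C8–aryl bond under a bulky biarylphosphine ligand.

**Step 7**
Reactants: 10 2-[4-(benzyloxy)-3-methoxyphenyl]-4-[4-(benzyloxy)-3-methoxybenzyl]-N,N-diethyl-3-methylbenzamide; 11 acrolein dimethyl acetal
Product: 16 8-[4-(benzyloxy)-3-methoxyphenyl]-6-[4-(benzyloxy)-3-methoxybenzyl]-2-methoxy-7-methylnaphthalen-1-ol, via ortho-lithiated amide 12 (not isolated), via arylmagnesium bromide 13 (not isolated), via ortho-(3-methoxyallyl)benzamide 14 (not isolated), via allyllithium 15 (not isolated)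
Conditions: s-BuLi (1.2 equiv), TMEDA, THF, −78 °C; MgBr2·OEt2, −78 to −20 °C; CuBr·SMe2 (10 mol %), 11, −20 to 0 °C; then LDA (3 equiv), −78 °C to rt; NH4Cl (aq)
Reagents that add atoms: none
Why: Proposed new method: the tertiary amide at C1 directs s-BuLi to C4a, the only free ortho position (C8 carries the aryl group), and after exchange to magnesium the aryl nucleophile displaces one methoxide of acrolein dimethyl acetal in a copper-catalysed SN2' step, which forms C4–C4a and leaves an enol ether whose methoxy-bearing terminus is C2. LDA then removes a benzylic/allylic proton at C4, and the 1-aryl-3-methoxyallyl anion attacks the amide carbonyl through C2 in a 6-exo-trig closure (attack through C4 would give a four-membered ring), after which loss of LiNEt2 and enolisation give the 1-naphtholate. The closest known reaction types are the LDA-induced anionic annulation of ortho-allylbenzamides to 1-naphthols and the copper-catalysed SN2' substitution of acrolein acetals by Grignard reagents; what is new is their union in one flask with an alkoxy-bearing allyl unit. No stereocentre is formed, and the E/Z mixture of the enol ether converges because the allyl anion equilibrates and C2 ends up aromatic. The selectivity needed is site selectivity in both deprotonations: complex-induced ortho-lithiation at −78 °C should outrun deprotonation of the diarylmethane CH2, and in the second stage excess LDA covers that CH2 while the far more acidic allylic position, not a remote C–H of the C8 aryl ring, supplies the ring-closing anion at low temperature.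

**Step 8**
Reactants: 16 8-[4-(benzyloxy)-3-methoxyphenyl]-6-[4-(benzyloxy)-3-methoxybenzyl]-2-methoxy-7-methylnaphthalen-1-ol
Product: 17 8-[4-(benzyloxy)-3-methoxyphenyl]-6-[4-(benzyloxy)-3-methoxybenzyl]-2-methoxy-7-methylnaphthalene-1,4-dione
Conditions: ON(SO3K)2 (2.5 equiv), KH2PO4, Bu4NHSO4, CH2Cl2/H2O, rt
Reagents that add atoms: Fremy's salt (dipotassium nitrosodisulfonate), [O]N(S(=O)(=O)[O-])S(=O)(=O)[O-].[K+].[K+]
Why: Teuber oxidation of the only free phenol should deliver oxygen at C4, para to the C1 hydroxyl, because C2 is blocked by OMe and the guaiacyl oxygens are benzylated.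

**Step 9**
Reactants: 17 8-[4-(benzyloxy)-3-methoxyphenyl]-6-[4-(benzyloxy)-3-methoxybenzyl]-2-methoxy-7-methylnaphthalene-1,4-dione
Product: 19 larreantin, via hydroquinone 18 (not isolated)
Conditions: H2 (1 atm), Pd/C, EtOAc/MeOH, rt; then air, rt
Reagents that add atoms: none
Why: Hydrogenolysis of both aryl benzyl ethers over palladium on carbon should also reduce the quinone to its hydroquinone, which air returns to the quinone without touching the guaiacyl phenols.

**Compound list**
1 | methyl 2,4-dihydroxy-3-methylbenzoate | COC(=O)c1ccc(O)c(C)c1O | starting material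
2 | methyl 2-hydroxy-3-methyl-4-(trifluoromethylsulfonyloxy)benzoate | COC(=O)c1ccc(OS(=O)(=O)C(F)(F)F)c(C)c1O | intermediate
3 | [4-(benzyloxy)-3-methoxyphenyl]methanol | COc1cc(CO)ccc1OCc1ccccc1 | starting material
4 | 1-(benzyloxy)-4-(chloromethyl)-2-methoxybenzene | COc1cc(CCl)ccc1OCc1ccccc1 | intermediate
5 | [4-(benzyloxy)-3-methoxybenzyl]zinc chloride | COc1cc(C[Zn]Cl)ccc1OCc1ccccc1 | intermediate
6 | methyl 4-[4-(benzyloxy)-3-methoxybenzyl]-2-hydroxy-3-methylbenzoate | COC(=O)c1ccc(Cc2ccc(OCc3ccccc3)c(OC)c2)c(C)c1O | intermediate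
7 | 4-[4-(benzyloxy)-3-methoxybenzyl]-N,N-diethyl-2-hydroxy-3-methylbenzamide | CCN(CC)C(=O)c1ccc(Cc2ccc(OCc3ccccc3)c(OC)c2)c(C)c1O | intermediate
8 | 3-[4-(benzyloxy)-3-methoxybenzyl]-6-(diethylcarbamoyl)-2-methylphenyl trifluoromethanesulfonate | CCN(CC)C(=O)c1ccc(Cc2ccc(OCc3ccccc3)c(OC)c2)c(C)c1OS(=O)(=O)C(F)(F)F | intermediate
9 | [4-(benzyloxy)-3-methoxyphenyl]boronic acid | COc1cc(B(O)O)ccc1OCc1ccccc1 | starting material
10 | 2-[4-(benzyloxy)-3-methoxyphenyl]-4-[4-(benzyloxy)-3-methoxybenzyl]-N,N-diethyl-3-methylbenzamide | CCN(CC)C(=O)c1ccc(Cc2ccc(OCc3ccccc3)c(OC)c2)c(C)c1-c1ccc(OCc2ccccc2)c(OC)c1 | intermediate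
11 | acrolein dimethyl acetal (3,3-dimethoxyprop-1-ene) | C=CC(OC)OC | starting material
12 | 6-lithio derivative of 10 (aryllithium at the position ortho to the amide) | CCN(CC)C(=O)c1c([Li])cc(Cc2ccc(OCc3ccccc3)c(OC)c2)c(C)c1-c1ccc(OCc2ccccc2)c(OC)c1 | intermediate
13 | corresponding arylmagnesium bromide | CCN(CC)C(=O)c1c([Mg]Br)cc(Cc2ccc(OCc3ccccc3)c(OC)c2)c(C)c1-c1ccc(OCc2ccccc2)c(OC)c1 | intermediate
14 | 2-[4-(benzyloxy)-3-methoxyphenyl]-4-[4-(benzyloxy)-3-methoxybenzyl]-N,N-diethyl-6-(3-methoxyprop-2-en-1-yl)-3-methylbenzamide (E/Z mixture) | CCN(CC)C(=O)c1c(CC=COC)cc(Cc2ccc(OCc3ccccc3)c(OC)c2)c(C)c1-c1ccc(OCc2ccccc2)c(OC)c1 | intermediate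
15 | allyllithium from 14 (lithium on the benzylic carbon of the methoxyallyl group) | CCN(CC)C(=O)c1c(C([Li])C=COC)cc(Cc2ccc(OCc3ccccc3)c(OC)c2)c(C)c1-c1ccc(OCc2ccccc2)c(OC)c1 | intermediate
16 | 8-[4-(benzyloxy)-3-methoxyphenyl]-6-[4-(benzyloxy)-3-methoxybenzyl]-2-methoxy-7-methylnaphthalen-1-ol | COc1ccc2cc(Cc3ccc(OCc4ccccc4)c(OC)c3)c(C)c(-c3ccc(OCc4ccccc4)c(OC)c3)c2c1O | intermediate
17 | 8-[4-(benzyloxy)-3-methoxyphenyl]-6-[4-(benzyloxy)-3-methoxybenzyl]-2-methoxy-7-methylnaphthalene-1,4-dione | COC1=CC(=O)c2cc(Cc3ccc(OCc4ccccc4)c(OC)c3)c(C)c(-c3ccc(OCc4ccccc4)c(OC)c3)c2C1=O | intermediate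
18 | 8-(4-hydroxy-3-methoxyphenyl)-6-(4-hydroxy-3-methoxybenzyl)-2-methoxy-7-methylnaphthalene-1,4-diol | COc1cc(O)c2cc(Cc3ccc(O)c(OC)c3)c(C)c(-c3ccc(O)c(OC)c3)c2c1O | intermediate
19 | larreantin | COC1=CC(=O)c2cc(Cc3ccc(O)c(OC)c3)c(C)c(-c3ccc(O)c(OC)c3)c2C1=O | target

**Step count and risks**
Total step count: 9. Longest linear sequence: 8 steps (1 → 2 → 6 → 7 → 8 → 10 → 16 → 17 → 19).

Steps most likely to fail:

1. Step 7. The base may deprotonate the diarylmethane CH2 in place of the ortho position or the allylic CH2. LDA may metalate the C8 aryl ring remotely and close it onto the amide to a fluorenone. The hindered aryl-magnesium species may be captured too slowly in the SN2' step, and the methoxyallyl unit may isomerise before ring closure. Fallback with known chemistry, from 10: ortho-lithiation (s-BuLi, TMEDA), exchange with MgBr2·OEt2 and allylation with allyl bromide would give the isolated ortho-allyl amide F1. LDA would close it to the methoxy-free 1-naphthol F2 by the known anionic annulation of ortho-allylbenzamides. Amine-mediated ortho-bromination (NBS, iPr2NH) would give the 2-bromo-1-naphthol F3, and Fremy's salt the 2-bromo-1,4-naphthoquinone F4. NaOMe in MeOH would then replace bromide by methoxide at C2 by addition–elimination, returning to the route at 17.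

2. Step 3. The free phenol may protonate the benzylzinc reagent, oxidative addition at the triflate beside the methyl group may be slow, and the benzylic zinc reagent may homocouple. Fallback, from 2: palladium-catalysed borylation with tetrahydroxydiboron would give the arylboronic acid F5. Commercial 4-(benzyloxy)-3-methoxybenzaldehyde and tosylhydrazide would give the N-tosylhydrazone F6. Heating F5 and F6 with K2CO3 in dioxane would join them by metal-free reductive coupling (diazo formation, boron-to-carbon aryl shift, protodeboronation), returning to the route at 6.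

3. Step 9. The quinone ring may be over-reduced, the vinylogous ester methoxy group may be lost by hydrogenolysis, and re-oxidation in air may be incomplete. Fallback, from 16: hydrogenolysis (H2, Pd/C) before the oxidation would give the tris-phenol F7. O2 with catalytic N,N'-bis(salicylidene)ethylenediaminocobalt (divalent cobalt) in DMF would then oxidise only the 1-naphthol, whose para position C4 is free, to the para-quinone, arriving at 19.

**Further compounds**
F1 | step 7 | 6-allyl-2-[4-(benzyloxy)-3-methoxyphenyl]-4-[4-(benzyloxy)-3-methoxybenzyl]-N,N-diethyl-3-methylbenzamide | CCN(CC)C(=O)c1c(CC=C)cc(Cc2ccc(OCc3ccccc3)c(OC)c2)c(C)c1-c1ccc(OCc2ccccc2)c(OC)c1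
F2 | step 7 | 8-[4-(benzyloxy)-3-methoxyphenyl]-6-[4-(benzyloxy)-3-methoxybenzyl]-7-methylnaphthalen-1-ol | Oc1cccc2cc(Cc3ccc(OCc4ccccc4)c(OC)c3)c(C)c(-c3ccc(OCc4ccccc4)c(OC)c3)c12
F3 | step 7 | 8-[4-(benzyloxy)-3-methoxyphenyl]-6-[4-(benzyloxy)-3-methoxybenzyl]-2-bromo-7-methylnaphthalen-1-ol | Oc1c(Br)ccc2cc(Cc3ccc(OCc4ccccc4)c(OC)c3)c(C)c(-c3ccc(OCc4ccccc4)c(OC)c3)c12
F4 | step 7 | 8-[4-(benzyloxy)-3-methoxyphenyl]-6-[4-(benzyloxy)-3-methoxybenzyl]-2-bromo-7-methylnaphthalene-1,4-dione | O=C1C(Br)=CC(=O)c2cc(Cc3ccc(OCc4ccccc4)c(OC)c3)c(C)c(-c3ccc(OCc4ccccc4)c(OC)c3)c21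
F5 | step 3 | [3-hydroxy-4-(methoxycarbonyl)-2-methylphenyl]boronic acid | COC(=O)c1ccc(B(O)O)c(C)c1O
F6 | step 3 | (E)-N'-[4-(benzyloxy)-3-methoxybenzylidene]-4-methylbenzenesulfonohydrazide | COc1cc(/C=N/NS(=O)(=O)c2ccc(C)cc2)ccc1OCc1ccccc1
F7 | step 9 | 8-(4-hydroxy-3-methoxyphenyl)-6-(4-hydroxy-3-methoxybenzyl)-2-methoxy-7-methylnaphthalen-1-ol | COc1ccc2cc(Cc3ccc(O)c(OC)c3)c(C)c(-c3ccc(O)c(OC)c3)c2c1O
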